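**Retrosynthetic overview**
1. Late stage: the C14 alcohol is oxidised to the aldehyde, C15 is acetylated, C13 is added by Mannich methylenation, and lactone ring B is closed from a C12 ester onto the 6α-hydroxyl. The C8 ester arrives, together with the C6 carbinol, in an Evans–Tishchenko reduction with (S)-2-methylbutanal.
2. C6, C7 and C8 all come from the achiral ten-membered 6,8-dione 16: transfer hydrogenation (C8), dianion alkylation (C7–C11), 1,3-anti reduction (C6).
3. Key disconnection: C7–C8 of ring A is a ketene two-carbon unit inserted into the C6–C9 bond of cyclooctadienone 11 (dichloroketene [2+2] on silyl enol ether 13, dechlorination, retro-aldol opening of the bicyclo[6.2.0] cyclobutanone; 8 → 10).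
4. Enabling feature: in ring A the oxygens on C6 and C8 flank C7 (a masked 1,3-diketone), and the remainder C9–C10=C1–C2–C3–C4=C5–C6, with both trisubstituted double bonds cis in the ring, is a cycloocta-1,5-diene as soon as C6 is bonded to C9.
5. Ketone 11 comes from vinylketene 9 (C3–C6, C15) and diene 8 (C1, C2, C9, C10, C14) by [2+2] then Cope (4 → 8). Ring order: cyclobutanone, eight-membered ring, ring A (ten-membered), ring B (lactone).

Key step: step 7

Remark: germacrane numbering is used (ring A C1–C10, lactone carbons C11–C13, C14 on C10, C15 on C4); the target is read as the trans-fused 6α,12-olide with H-7α and 8β-acyloxy (6R,7R,8R), both ring double bonds cis within ring A (CIP 1(10)E,4E), and an (S)-2-methylbutanoate.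
Assumption: 4-methylfuran-2(5H)-one, 2-methyl-2-vinyloxirane and (S)-2-methylbutan-1-ol are bought; 10, 14 and 15 are racemic and 16 is achiral, so absolute configuration enters at step 8.

**Route**

Step 1
Reactants: 1 4-methylfuran-2(5H)-one
Product: 4 (2Z)-4-[(tert-butyldiphenylsilyl)oxy]-3-methylbut-2-enoic acid, via sodium hydroxy-enoate 2 (not isolated), via bis-silyl derivative 3 (not isolated)
Conditions: NaOH (1.0 equiv), MeOH/H2O, rt; evaporate; t-BuPh2SiCl (2.2 equiv), imidazole, DMF, rt; K2CO3 (cat.), MeOH/THF/H2O, 0 °C; citric acid to pH 4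
Reagents that add atoms: sodium hydroxide [Na+].[OH-]; tert-butyl(chloro)diphenylsilane CC(C)(C)[Si](Cl)(c1ccccc1)c1ccccc1
Why: Saponification opens the butenolide with retention of the Z geometry, and bis-silylation of the dry salt followed by selective hydrolysis of the labile silyl ester should give the protected acid (standard lactone to silyloxy acid protocol).

Step 2
Reactants: 4 (2Z)-4-[(tert-butyldiphenylsilyl)oxy]-3-methylbut-2-enoic acid
Product: 5 (2Z)-4-[(tert-butyldiphenylsilyl)oxy]-3-methylbut-2-enoyl chloride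
Conditions: 1-chloro-N,N,2-trimethylprop-1-en-1-amine (1.1 equiv), CH2Cl2, 0 °C; used as a solution
Reagents that add atoms: 1-chloro-N,N,2-trimethylprop-1-en-1-amine CC(C)=C(Cl)N(C)C
Why: Acid chloride formation with an α-chloroenamine is neutral (no HCl), so the silyl ether should survive and the Z-enoyl chloride should not relactonise before use.

Step 3
Reactants: 6 2-methyl-2-vinyloxirane (racemic)
Product: 7 2-methylidenebut-3-en-1-ol
Conditions: LiN(iPr)2 (1.3 equiv), Et2O, 0 °C → rt; H2O
Reagents that add atoms: none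
Why: Base-induced isomerisation of an epoxide to an allylic alcohol; the only β-hydrogens are on the methyl group, so syn elimination should give the 2-(hydroxymethyl)butadiene.

Step 4
Reactants: 7 2-methylidenebut-3-en-1-ol
Product: 8 1-methoxy-4-{[(2-methylidenebut-3-en-1-yl)oxy]methyl}benzene
Conditions: NaH, 4-methoxybenzyl chloride, Bu4NI (cat.), THF, 0 °C → rt
Reagents that add atoms: 4-methoxybenzyl chloride COc1ccc(CCl)cc1
Why: Williamson etherification of the primary allylic alkoxide.

Step 5
Reactants: 5 (2Z)-4-[(tert-butyldiphenylsilyl)oxy]-3-methylbut-2-enoyl chloride; 8 1-methoxy-4-{[(2-methylidenebut-3-en-1-yl)oxy]methyl}benzene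
Product: 11 (2E,6E)-3-{[(tert-butyldiphenylsilyl)oxy]methyl}-7-{[(4-methoxybenzyl)oxy]methyl}cycloocta-2,6-dien-1-one (both ring double bonds cis in the ring), via vinylketene 9 (not isolated), via dialkenylcyclobutanone 10 (not isolated)
Conditions: Et3N (1.3 equiv), 8 (1.5 equiv), toluene, 0 °C → rt; filter; 105 °C
Reagents that add atoms: none
Why: 1,4-Dehydrochlorination of 5 at the unhindered methyl group gives vinylketene 9, which should add [2+2] to the more substituted double bond of 8 (ketene carbonyl carbon to the CH2 terminus, as with isoprene), and the 2,3-dialkenylcyclobutanone 10 then undergoes a boat-type Cope rearrangement through its cis isomer while the trans isomer feeds in by epimerisation α to the ketone, so that both isomers converge on 11 with both new double bonds necessarily cis in the eight-membered ring (vinylketene/diene [4+4] annulation).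

Step 6
Reactants: 11 cyclooctadienone
Product: 13 1-{[(tert-butyldiphenylsilyl)oxy]methyl}-5-{[(4-methoxybenzyl)oxy]methyl}-3-(trimethylsilyloxy)cycloocta-1,3,5-triene (silyl enol ether across C6=C9), via lithium dienolate 12 (not isolated)
Conditions: LiN(iPr)2 (1.1 equiv), THF, −78 °C; Me3SiCl; cold aq. NaHCO3/pentane work-up, used at once
Reagents that add atoms: chlorotrimethylsilane C[Si](C)(C)Cl
Why: Kinetic deprotonation of the enone at the α' carbon C9 (also allylic) and O-silylation give the cross-conjugated silyl enol ether, which is used cold and immediately to outrun 6π-electrocyclisation of the cyclooctatriene.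

Step 7
Reactants: 13 silyl enol ether
Product: 16 (4E,8E)-5-{[(tert-butyldiphenylsilyl)oxy]methyl}-9-{[(4-methoxybenzyl)oxy]methyl}cyclodeca-4,8-diene-1,3-dione (ring A; germacrane C6 and C8 ketones; both ring double bonds cis in the ring), via dichlorocyclobutanone adduct 14 (not isolated), via siloxycyclobutanone 15 (not isolated)
Conditions: Cl2CHCOCl (1.3 equiv), Et3N (1.3 equiv), hexane, 0 °C → rt; filter; Zn dust, AcOH, i-PrOH/H2O, 0 °C; then 45 °C
Reagents that add atoms: dichloroacetyl chloride ClC(Cl)C(Cl)=O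
Why: Dichloroketene, made in situ, adds across the electron-rich C6=C9 enol ether bond of 13 (carbonyl carbon to C9, CCl2 to C6) to give the cis-fused bicyclo[6.2.0] cyclobutanone 14, zinc removes both chlorines (15), and protodesilylation releases a 3-hydroxycyclobutanone that undergoes retro-aldol cleavage of the ring-fusion bond C6–C9, so the eight-membered ring becomes ring A with C7 and C8 inserted. The closest known reaction type is the two-carbon ring expansion of cycloalkanone silyl enol ethers to cycloalkane-1,3-diones by dichloroketene [2+2] cycloaddition, zinc/acetic acid dechlorination and retro-aldol opening. The only ring closed is the transient cyclobutanone, formed by [2+2] cycloaddition of the ketene C=C onto the enol ether (suprafacial on the alkene, hence cis-fused); ring A is not closed but arises by fragmentation of the shared bond. No stereocentre survives in 16 (the two centres of 14 and 15 are destroyed in the opening), and both ring double bonds keep the cis geometry fixed in the eight-membered ring because neither is touched. The step needs site selectivity for C9 over the vinylogous terminus C1 and cleavage of C6–C9 rather than C6–C7: the first should be secured because attack at C1 would have to close on fully substituted C10 next to CCl2 and because the tub-shaped triene is poorly conjugated, the second by dechlorinating before desilylation (no CCl2 carbanion) and by the allylic, enolate-stabilised carbanion at C9 together with relief of cyclobutane strain.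

Step 8
Reactants: 16 ring A 6,8-dione
Product: 17 (8R)-8-hydroxy-14-(4-methoxybenzyloxy)-15-(tert-butyldiphenylsilyloxy)-11,12,13-trinorgermacra-1(10),4-dien-6-one (8β-OH)
Conditions: RuCl[(R,R)-TsDPEN](p-cymene) (2 mol%), HCO2H/Et3N (5:2), CH2Cl2, rt
Reagents that add atoms: none
Why: Noyori–Ikariya transfer hydrogenation should reduce the more electrophilic, non-conjugated C8 carbonyl of the 1,3-diketone once, with the neighbouring C6 carbonyl acting as the directing π-group so that the (R,R) ligand should give the 8R alcohol (assignment by analogy to aryl ketones, to be confirmed on the first batch), while the enone and the trisubstituted alkenes stay untouched.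

Step 9
Reactants: 17 8β-hydroxy-6-ketone
Product: 19 tert-butyl (7R,8R)-8-hydroxy-14-(4-methoxybenzyloxy)-6-oxo-15-(tert-butyldiphenylsilyloxy)-13-norgermacra-1(10),4-dien-12-oate (C7 side chain cis to 8-OH on the ring), via dilithium alkoxide-enolate 18 (not isolated)
Conditions: LiN(iPr)2 (2.3 equiv), THF, −78 → −40 °C; DMPU; BrCH2CO2t-Bu (1.2 equiv), −78 °C; AcOH quench at −78 °C
Reagents that add atoms: tert-butyl bromoacetate BrCC(=O)OC(C)(C)C
Why: Fráter–Seebach-type alkylation of the β-hydroxy ketone dianion: the lithium alkoxide–enolate chelate should be alkylated at C7 on the face opposite to C9, setting C7 anti to the C8 oxygen (C11 β, H-7α), and the tert-butyl ester resists attack by the alkoxide at low temperature.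

Step 10
Reactants: 20 (S)-2-methylbutan-1-ol
Product: 21 (S)-2-methylbutanal
Conditions: TEMPO (5 mol%), PhI(OAc)2 (1.1 equiv), CH2Cl2, rt; used as a solution
Reagents that add atoms: none
Why: Nitroxyl-catalysed oxidation of the primary alcohol stops at the aldehyde and is non-basic, so the α-stereocentre should not be enolised.

Step 11
Reactants: 19 β-hydroxy ketone ester; 21 (S)-2-methylbutanal
Product: 22 tert-butyl (6R,7S,8R)-6-hydroxy-14-(4-methoxybenzyloxy)-8-[(2S)-2-methylbutanoyloxy]-15-(tert-butyldiphenylsilyloxy)-13-norgermacra-1(10),4-dien-12-oate (6α-OH; 8β-ester)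
Conditions: SmI2 (0.3 equiv), 21 (5 equiv), THF, −10 °C
Reagents that add atoms: none
Why: Evans–Tishchenko reduction: the samarium-bound hemiacetal formed from the C8 hydroxyl and 21 delivers hydride intramolecularly to the C6 ketone through a chair-like chelate, which should give the 1,3-anti C6 alcohol and leave the (S)-2-methylbutanoyl group on O8, so the two oxygens are differentiated for lactonisation.

Step 12
Reactants: 22 hydroxy diester
Product: 25 (6R,7R,8R)-14-(4-methoxybenzyloxy)-8-[(2S)-2-methylbutanoyloxy]-15-(tert-butyldiphenylsilyloxy)-13-norgermacra-1(10),4-dien-12,6-olide (trans-fused ring B), via bis-trimethylsilyl derivative 23 (not isolated), via hydroxy acid 24 (not isolated)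
Conditions: Me3SiOTf (3.5 equiv), 2,6-lutidine (5 equiv), CH2Cl2, 0 °C; aq. citric acid/THF, rt; PPTS (cat.), toluene, 40 °C
Reagents that add atoms: none
Why: The silyl triflate converts the tert-butyl ester into a silyl ester without protic acid (so the allylic C6 carbinol is not ionised), aqueous acid frees the γ-hydroxy acid, and mild acid catalysis closes ring B by 5-exo-trig lactonisation onto the only free hydroxyl with the H-6/H-7 trans relationship already set.

Step 13
Reactants: 25 lactone
Product: 29 (6R,7R,8R)-14-(4-methoxybenzyloxy)-8-[(2S)-2-methylbutanoyloxy]-15-(tert-butyldiphenylsilyloxy)germacra-1(10),4,11(13)-trien-12,6-olide, via lithium lactone enolate 26 (not isolated), via Mannich base 27 (not isolated), via ammonium iodide 28 (not isolated)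
Conditions: LiN(SiMe3)2 (1.15 equiv), THF, −78 °C; CH2=NMe2 iodide (3 equiv), −78 °C → rt; MeI, CH2Cl2/MeOH, rt; sat. aq. NaHCO3, rt
Reagents that add atoms: dimethyl(methylidene)ammonium iodide C=[N+](C)C.[I-]
Why: The lactone α-CH2 is markedly more acidic than the α-branched ester, so one equivalent of the silylamide should enolise only the lactone, and Mannich reaction with the iminium salt, N-methylation and base-induced elimination install the exocyclic methylene (classical α-methylenation).

Step 14
Reactants: 29 α-methylene lactone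
Product: 30 (6R,7R,8R)-15-hydroxy-14-(4-methoxybenzyloxy)-8-[(2S)-2-methylbutanoyloxy]germacra-1(10),4,11(13)-trien-12,6-olide
Conditions: HF·pyridine, pyridine, THF, 0 °C → rt
Reagents that add atoms: none
Why: Buffered fluoride cleaves the primary silyl ether without touching the benzyl-type ether, the esters or the Michael acceptor.

Step 15
Reactants: 30 C15 alcohol
Product: 31 (6R,7R,8R)-15-acetoxy-14-(4-methoxybenzyloxy)-8-[(2S)-2-methylbutanoyloxy]germacra-1(10),4,11(13)-trien-12,6-olide
Conditions: Ac2O, pyridine, CH2Cl2, 0 °C → rt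
Reagents that add atoms: acetic anhydride CC(=O)OC(C)=O
Why: Acetylation of the unhindered primary allylic alcohol under pyridine catalysis.

Step 16
Reactants: 31 C15 acetate
Product: 33 15-acetoxy-8β-[(2S)-2-methylbutanoyloxy]-14-oxogermacra-1(10),4,11(13)-trien-12,6α-olide (6R,7R,8R; target), via C14 allylic alcohol 32 (not isolated)
Conditions: DDQ (1.3 equiv), CH2Cl2/pH 7 buffer, 0 °C; filter; MnO2 (15 equiv), CH2Cl2, rt
Reagents that add atoms: none
Why: Oxidative cleavage of the 4-methoxybenzyl ether by DDQ and chemoselective allylic oxidation with MnO2 should give the α,β-unsaturated aldehyde under neutral conditions that leave the ring-cis C1=C10 geometry untouched.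

**Compound list**
1 | 4-methylfuran-2(5H)-one | CC1=CC(=O)OC1 | starting material
2 | sodium (2Z)-4-hydroxy-3-methylbut-2-enoate | [Na+].[O-]C(=O)/C=C(C)\CO | intermediate (not isolated)
3 | tert-butyldiphenylsilyl (2Z)-4-[(tert-butyldiphenylsilyl)oxy]-3-methylbut-2-enoate | CC(C)(C)[Si](c1ccccc1)(c1ccccc1)OC(=O)/C=C(C)\CO[Si](c1ccccc1)(c1ccccc1)C(C)(C)C | intermediate (not isolated)
4 | (2Z)-4-[(tert-butyldiphenylsilyl)oxy]-3-methylbut-2-enoic acid | OC(=O)/C=C(C)\CO[Si](c1ccccc1)(c1ccccc1)C(C)(C)C | intermediate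
5 | (2Z)-4-[(tert-butyldiphenylsilyl)oxy]-3-methylbut-2-enoyl chloride | ClC(=O)/C=C(C)\CO[Si](c1ccccc1)(c1ccccc1)C(C)(C)C | intermediate
6 | 2-methyl-2-vinyloxirane (racemic) | CC1(C=C)CO1 | starting material
7 | 2-methylidenebut-3-en-1-ol | OCC(=C)C=C | intermediate
8 | 1-methoxy-4-{[(2-methylidenebut-3-en-1-yl)oxy]methyl}benzene | C=CC(=C)COCc1ccc(OC)cc1 | intermediate
9 | 3-{[(tert-butyldiphenylsilyl)oxy]methyl}buta-1,3-dien-1-one (vinylketene) | O=C=CC(=C)CO[Si](c1ccccc1)(c1ccccc1)C(C)(C)C | intermediate (not isolated)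
10 | 3-ethenyl-3-{[(4-methoxybenzyl)oxy]methyl}-2-(3-{[tert-butyl(diphenyl)silyl]oxy}prop-1-en-2-yl)cyclobutan-1-one (cis/trans mixture, racemic; stereocentres left open because both epimers converge) | O=C1CC(COCc2ccc(OC)cc2)(C=C)C1C(=C)CO[Si](c2ccccc2)(c2ccccc2)C(C)(C)C | intermediate (not isolated)
11 | (2E,6E)-3-{[(tert-butyldiphenylsilyl)oxy]methyl}-7-{[(4-methoxybenzyl)oxy]methyl}cycloocta-2,6-dien-1-one (both double bonds ring-cis) | O=C1/C=C(/CO[Si](c2ccccc2)(c2ccccc2)C(C)(C)C)CC/C=C(/COCc2ccc(OC)cc2)C1 | intermediate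
12 | lithium dienolate of 11 (O on C6, C6=C9) | [Li+].[O-]/C1=C/C(COCc2ccc(OC)cc2)=C\CC/C(CO[Si](c2ccccc2)(c2ccccc2)C(C)(C)C)=C\1 | intermediate (not isolated)
13 | 1-{[(tert-butyldiphenylsilyl)oxy]methyl}-5-{[(4-methoxybenzyl)oxy]methyl}-3-(trimethylsilyloxy)cycloocta-1,3,5-triene (all ring-cis) | C[Si](C)(C)O/C1=C/C(COCc2ccc(OC)cc2)=C\CC/C(CO[Si](c2ccccc2)(c2ccccc2)C(C)(C)C)=C\1 | intermediate
14 | cis-fused 10,10-dichloro-3-{[(tert-butyldiphenylsilyl)oxy]methyl}-7-{[(4-methoxybenzyl)oxy]methyl}-1-(trimethylsilyloxy)bicyclo[6.2.0]deca-2,6-dien-9-one (racemic, one enantiomer drawn) | C[Si](C)(C)O[C@@]12/C=C(/CO[Si](c3ccccc3)(c3ccccc3)C(C)(C)C)CC/C=C(/COCc3ccc(OC)cc3)[C@@H]1C(=O)C2(Cl)Cl | intermediate (not isolated)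
15 | cis-fused 3-{[(tert-butyldiphenylsilyl)oxy]methyl}-7-{[(4-methoxybenzyl)oxy]methyl}-1-(trimethylsilyloxy)bicyclo[6.2.0]deca-2,6-dien-9-one (racemic, one enantiomer drawn) | C[Si](C)(C)O[C@@]12/C=C(/CO[Si](c3ccccc3)(c3ccccc3)C(C)(C)C)CC/C=C(/COCc3ccc(OC)cc3)[C@@H]1C(=O)C2 | intermediate (not isolated)
16 | (4E,8E)-5-{[(tert-butyldiphenylsilyl)oxy]methyl}-9-{[(4-methoxybenzyl)oxy]methyl}cyclodeca-4,8-diene-1,3-dione (both double bonds ring-cis) | O=C1/C=C(/CO[Si](c2ccccc2)(c2ccccc2)C(C)(C)C)CC/C=C(/COCc2ccc(OC)cc2)CC(=O)C1 | intermediate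
17 | (8R)-8-hydroxy-14-(4-methoxybenzyloxy)-15-(tert-butyldiphenylsilyloxy)-11,12,13-trinorgermacra-1(10),4-dien-6-one | O=C1/C=C(/CO[Si](c2ccccc2)(c2ccccc2)C(C)(C)C)CC/C=C(/COCc2ccc(OC)cc2)C[C@@H](O)C1 | intermediate
18 | dilithium C8-alkoxide C6-enolate of 17 (ring-cis enolate assumed) | [Li+].[Li+].[O-]/C1=C/[C@H]([O-])C/C(COCc2ccc(OC)cc2)=C\CC/C(CO[Si](c2ccccc2)(c2ccccc2)C(C)(C)C)=C\1 | intermediate (not isolated)
19 | tert-butyl (7R,8R)-8-hydroxy-14-(4-methoxybenzyloxy)-6-oxo-15-(tert-butyldiphenylsilyloxy)-13-norgermacra-1(10),4-dien-12-oate | O=C1/C=C(/CO[Si](c2ccccc2)(c2ccccc2)C(C)(C)C)CC/C=C(/COCc2ccc(OC)cc2)C[C@@H](O)[C@H]1CC(=O)OC(C)(C)C | intermediate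
20 | (S)-2-methylbutan-1-ol | OC[C@@H](C)CC | starting material
21 | (S)-2-methylbutanal | O=C[C@@H](C)CC | intermediate
22 | tert-butyl (6R,7S,8R)-6-hydroxy-14-(4-methoxybenzyloxy)-8-[(2S)-2-methylbutanoyloxy]-15-(tert-butyldiphenylsilyloxy)-13-norgermacra-1(10),4-dien-12-oate | O[C@@H]1/C=C(/CO[Si](c2ccccc2)(c2ccccc2)C(C)(C)C)CC/C=C(/COCc2ccc(OC)cc2)C[C@@H](OC(=O)[C@@H](C)CC)[C@H]1CC(=O)OC(C)(C)C | intermediate
23 | trimethylsilyl ester, 6-O-trimethylsilyl ether of the acid of 22 | C[Si](C)(C)O[C@@H]1/C=C(/CO[Si](c2ccccc2)(c2ccccc2)C(C)(C)C)CC/C=C(/COCc2ccc(OC)cc2)C[C@@H](OC(=O)[C@@H](C)CC)[C@H]1CC(=O)O[Si](C)(C)C | intermediate (not isolated)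
24 | 6α-hydroxy-12-oic acid corresponding to 22 | O[C@@H]1/C=C(/CO[Si](c2ccccc2)(c2ccccc2)C(C)(C)C)CC/C=C(/COCc2ccc(OC)cc2)C[C@@H](OC(=O)[C@@H](C)CC)[C@H]1CC(=O)O | intermediate (not isolated)
25 | (6R,7R,8R)-14-(4-methoxybenzyloxy)-8-[(2S)-2-methylbutanoyloxy]-15-(tert-butyldiphenylsilyloxy)-13-norgermacra-1(10),4-dien-12,6-olide | C1C(=O)O[C@@H]2/C=C(/CO[Si](c3ccccc3)(c3ccccc3)C(C)(C)C)CC/C=C(/COCc3ccc(OC)cc3)C[C@@H](OC(=O)[C@@H](C)CC)[C@@H]12 | intermediate
26 | lithium enolate of lactone 25 | [Li+].C1=C([O-])O[C@@H]2/C=C(/CO[Si](c3ccccc3)(c3ccccc3)C(C)(C)C)CC/C=C(/COCc3ccc(OC)cc3)C[C@@H](OC(=O)[C@@H](C)CC)[C@@H]12 | intermediate (not isolated)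
27 | 11-[(dimethylamino)methyl] lactone (C11 epimers) | CN(C)CC1C(=O)O[C@@H]2/C=C(/CO[Si](c3ccccc3)(c3ccccc3)C(C)(C)C)CC/C=C(/COCc3ccc(OC)cc3)C[C@@H](OC(=O)[C@@H](C)CC)[C@@H]12 | intermediate (not isolated)
28 | 11-[(trimethylammonio)methyl] lactone iodide (C11 epimers) | C[N+](C)(C)CC1C(=O)O[C@@H]2/C=C(/CO[Si](c3ccccc3)(c3ccccc3)C(C)(C)C)CC/C=C(/COCc3ccc(OC)cc3)C[C@@H](OC(=O)[C@@H](C)CC)[C@@H]12.[I-] | intermediate (not isolated)
29 | (6R,7R,8R)-14-(4-methoxybenzyloxy)-8-[(2S)-2-methylbutanoyloxy]-15-(tert-butyldiphenylsilyloxy)germacra-1(10),4,11(13)-trien-12,6-olide | C=C1C(=O)O[C@@H]2/C=C(/CO[Si](c3ccccc3)(c3ccccc3)C(C)(C)C)CC/C=C(/COCc3ccc(OC)cc3)C[C@@H](OC(=O)[C@@H](C)CC)[C@@H]12 | intermediate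
30 | (6R,7R,8R)-15-hydroxy-14-(4-methoxybenzyloxy)-8-[(2S)-2-methylbutanoyloxy]germacra-1(10),4,11(13)-trien-12,6-olide | C=C1C(=O)O[C@@H]2/C=C(/CO)CC/C=C(/COCc3ccc(OC)cc3)C[C@@H](OC(=O)[C@@H](C)CC)[C@@H]12 | intermediate
31 | (6R,7R,8R)-15-acetoxy-14-(4-methoxybenzyloxy)-8-[(2S)-2-methylbutanoyloxy]germacra-1(10),4,11(13)-trien-12,6-olide | C=C1C(=O)O[C@@H]2/C=C(/COC(C)=O)CC/C=C(/COCc3ccc(OC)cc3)C[C@@H](OC(=O)[C@@H](C)CC)[C@@H]12 | intermediate
32 | (6R,7R,8R)-15-acetoxy-14-hydroxy-8-[(2S)-2-methylbutanoyloxy]germacra-1(10),4,11(13)-trien-12,6-olide | C=C1C(=O)O[C@@H]2/C=C(/COC(C)=O)CC/C=C(/CO)C[C@@H](OC(=O)[C@@H](C)CC)[C@@H]12 | intermediate (not isolated)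
33 | 15-acetoxy-8β-[(2S)-2-methylbutanoyloxy]-14-oxogermacra-1(10),4,11(13)-trien-12,6α-olide (6R,7R,8R) | C=C1C(=O)O[C@@H]2/C=C(/COC(C)=O)CC/C=C(/C=O)C[C@@H](OC(=O)[C@@H](C)CC)[C@@H]12 | target

**Totals**
Total step count: 16. Longest linear sequence: 13 steps (1 → 4 → 5 → 11 → 13 → 16 → 17 → 19 → 22 → 25 → 29 → 30 → 31 → 33).

**Steps most likely to fail**

Step 7. The ketene may bond first at the vinylogous terminus C1 of the C6=C9–C10=C1 siloxydiene (cycloaddition across C1=C10 or a [4+2] mode), the trienol ether may electrocyclise before it is trapped, or the hydroxycyclobutanone may open toward C7. Fallback, from 11 and back at 16: the competing π-bond is removed for the duration of the ring expansion. OsO4 (cat.)/NMO should dihydroxylate only the electron-rich C1=C10 bond of 11 (the enone double bond is inert) to give cis-diol F1, and 1,1'-thiocarbonyldiimidazole closes cyclic thionocarbonate F2. Enolisation and silylation as in step 6 give silyl enol ether F3, now a plain 2-siloxydiene, for which ketene addition at the siloxy-bearing double bond is the normal course. The conditions of step 7 then lead through dichlorocyclobutanone F4 and its dechlorinated form F5 to ring-expanded dione thionocarbonate F6. Corey–Winter olefination with P(OMe)3 (toluene, 110 °C), a stereospecific syn elimination, restores the ring-cis C1=C10 bond and gives 16.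

Step 9. Facial selectivity of the alkylation may be poor in the ten-membered chelate, the enone may be deprotonated at a γ position, or the C8 alkoxide may attack the new ester. Fallback, from 16 and back at 19: alkylate first, reduce second. K2CO3 and tert-butyl bromoacetate in acetone should C-alkylate the 1,3-dione at C7 to give 2-substituted dione F7, whose C7 centre epimerises freely through the enol. Transfer hydrogenation with the enantiomer of RuCl(TsDPEN)(p-cymene) that delivers the required C8 configuration then runs as a dynamic kinetic resolution and should give 19 directly, bypassing 17; the relative configuration at C7/C8 must be checked at this point.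

Step 11. The α-branched aldehyde may enolise and lose configuration on the Lewis-acidic samarium centre, and hydride transfer to the hindered, conjugated C6 ketone may be slow. Fallback, from 19 and back at 22: fix the acyl group first and reduce under reagent control. (S)-2-Methylbutanoyl chloride and pyridine (CH2Cl2, −20 °C) give β-acyloxy ketone F8, kept cold to avoid β-elimination. Corey–Bakshi–Shibata reduction ((R)-B-methyl oxazaborolidine, catecholborane, −78 °C, alkenyl branch taken as the large group) should then give the 6α-alcohol 22.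

**Further compounds**
F1 | step 7 | cis-1,10-diol of 11 (racemic, one enantiomer drawn) | O=C1/C=C(/CO[Si](c2ccccc2)(c2ccccc2)C(C)(C)C)CC[C@H](O)[C@@](O)(COCc2ccc(OC)cc2)C1
F2 | step 7 | cyclic 1,10-thionocarbonate of F1 | O=C1/C=C(/CO[Si](c2ccccc2)(c2ccccc2)C(C)(C)C)CC[C@@H]2OC(=S)O[C@]2(COCc2ccc(OC)cc2)C1
F3 | step 7 | trimethylsilyl enol ether (C6=C9) of F2 | C[Si](C)(C)O/C1=C/[C@@]2(COCc3ccc(OC)cc3)OC(=S)O[C@H]2CC/C(CO[Si](c3ccccc3)(c3ccccc3)C(C)(C)C)=C\1
F4 | step 7 | dichlorocyclobutanone adduct of F3 (cis-fused, ring-fusion centres as mixture) | C[Si](C)(C)OC12/C=C(/CO[Si](c3ccccc3)(c3ccccc3)C(C)(C)C)CC[C@@H]3OC(=S)O[C@]3(COCc4ccc(OC)cc4)C1C(=O)C2(Cl)Cl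
F5 | step 7 | dechlorinated siloxycyclobutanone from F4 | C[Si](C)(C)OC12/C=C(/CO[Si](c3ccccc3)(c3ccccc3)C(C)(C)C)CC[C@@H]3OC(=S)O[C@]3(COCc4ccc(OC)cc4)C1C(=O)C2
F6 | step 7 | ring-expanded cyclodec-4-ene-1,3-dione 8,9-thionocarbonate | O=C1/C=C(/CO[Si](c2ccccc2)(c2ccccc2)C(C)(C)C)CC[C@@H]2OC(=S)O[C@]2(COCc2ccc(OC)cc2)CC(=O)C1
F7 | step 9 | tert-butyl 2-(1,3-dioxocyclodecadien-2-yl)acetate (16 alkylated at C7, C7 configurationally labile) | O=C1/C=C(/CO[Si](c2ccccc2)(c2ccccc2)C(C)(C)C)CC/C=C(/COCc2ccc(OC)cc2)CC(=O)C1CC(=O)OC(C)(C)C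
F8 | step 11 | 8-O-[(2S)-2-methylbutanoyl] derivative of 19 | O=C1/C=C(/CO[Si](c2ccccc2)(c2ccccc2)C(C)(C)C)CC/C=C(/COCc2ccc(OC)cc2)C[C@@H](OC(=O)[C@@H](C)CC)[C@H]1CC(=O)OC(C)(C)C
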